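The numbers in the tables come from a simulation for substances that don't exist, and the scatter is random.

I decided to leave the large question, how fast the starting material goes, to the readings, and to reckon the small one: how much of it never reaches the target.

all flasks: starting material 20 mM

|  | precatalyst | remark | time |
|---|---|---|---|
| west | 0.16 mol% | run made earlier |  |
| north | 0.64 mol% | run made earlier |  |
| flask | 0.32 mol% |  | 2.5 h |

| run | time / min | target / % | starting material / % |
|---|---|---|---|
| west | 25.0 | 7.1 | 90.2 |
| west | 50.0 | 22.3 | 72.7 |
| west | 60.0 | 28.9 | 65.1 |
| west | 90.0 | 47.1 | 44.4 |
| north | 25.0 | 24.5 | 73.4 |
| north | 50.0 | 62.3 | 33.7 |
| north | 60.0 | 72.8 | 22.2 |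
| north | 90.0 | 90.9 | 5.1 |

(each reading ± 1 percentage point)

- amount of target in percent of the starting material charged, at 15 min, 50 min and 2.5 h

West and north differ in loading, and at 90.0 min west held 47.1 % target against 90.9 % in north. Adding target and starting material, west fell short of the charge by 8.50 % and north by 4.00 %, about half as much.

More catalyst thus meant less loss, which suggests a parallel first-order loss that ignores the catalyst and simply lasts as long as starting material stands. So I took the area, the integral over time of [starting material] as a share of its charge. It was 67.5 min in west and 42.0 min in north, because north used its starting material sooner. Each shortfall is a difference of scattered readings, so I pooled the two runs into one side-loss constant, the shortfall per minute of area: 0.00114 /min.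

The flask's loading lies between the two, so I gave it their mean area, 54.7 min, up to 90.0 min. That made the side loss 6.24 %, a little more with the late tail, and put the target near 93.8 % less whatever starting material remained.

The forecast said 5 %, 38.3 % and 88 %, on a loss that “fits a catalyst-independent first-order side loss”. Its constant was 0.0013 /min where mine was 0.00114 /min, and its side loss at the end was 8 %.

The flask gave 5.34 %, 39.5 % and 90.1 %.

    starting material + free catalyst → free catalyst + target (k = 605 /M/min)
    starting material → side product (k = 0.00106 /min)
    starting material + free catalyst → spent catalyst (k = 0.0640 /M/min)
    precatalyst → free catalyst (k = 0.0137 /min)

The forecast held. The main reason the flask's target stopped short of the charge is the side step. At 2.50 h the flask held 6.56 % side product, while my 0.00114 /min on the area of 54.7 min had given 6.24 % up to 90.0 min, before the late tail. The same flask run without that step gave 96.1 % target instead of 90.1 %, a gain of 6 percentage points and 61 % of what is missing. The step to spent catalyst turned over 0.00953 % of the charge.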